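**Overview**

- Disconnections: first the two aryl–CH2 bonds that join each bridging methylene to the one unsubstituted carbon of an outer ring; then the two CH2–central-ring bonds (Mannich); last the three aryl–acyl bonds (Friedel-Crafts) and the hindered aryl O–CH3 bond.
- Forward order: no ring is built and three purchased benzene rings are kept. The outer ketone comes from 2-methylphloroglucinol (acylation, bis-MOM protection, O-methylation, deprotection), the central ring from phloroglucinol (acylation, double aminomethylation), and the three rings are joined from the centre outward in one operation.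
- Enabling feature: C3 and C5 of the central 1-butanoyl-2,4,6-trihydroxybenzene ring each lie between two phenolic OH groups (on C2/C4 and on C4/C6), so a CH2 attached there can become the exocyclic carbon of an ortho-quinone methide. Each outer ring has one unsubstituted carbon (C5), between the C4 and C6 hydroxyls and para to the C2 methoxy group, to act as the nucleophile.
- Stereochemistry: the target has no stereocentre and no stereogenic double bond, so nothing has to be set.

Key step: step 7

Assumption: in step 2 the hydroxyl flanked by the C-methyl and the butanoyl group is taken to be the one that stays free, in line with the partial alkylation behaviour of C-methylated phloroacylphenones; the structure of the bis-ether is to be confirmed by NOE before the sequence continues.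

**Route**

Step 1
Reactants: 1 2-methylphloroglucinol (2-methylbenzene-1,3,5-triol); 2 butanoyl chloride
Product: 3 1-(2,4,6-trihydroxy-3-methylphenyl)butan-1-one (3-methylphlorobutyrophenone)
Conditions: AlCl3 (3.5 equiv), PhNO2-CH2Cl2, 0 °C to 40 °C; then ice, aq HCl
Reagents that add atoms: none
Why: Friedel-Crafts C-acylation; the two unsubstituted carbons of 1 are equivalent and the first acyl group, held in an aluminium chelate, deactivates the ring towards a second acylation, so a single mono-ketone should result.

Step 2
Reactants: 3 1-(2,4,6-trihydroxy-3-methylphenyl)butan-1-one
Product: 4 1-[2-hydroxy-4,6-bis(methoxymethoxy)-3-methylphenyl]butan-1-one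
Conditions: MOMCl (2.1 equiv), iPr2NEt (2.5 equiv), CH2Cl2, 0 °C to rt
Reagents that add atoms: chloromethyl methyl ether (MOMCl), COCCl
Why: O-alkylation of phenols with a chloromethyl ether (methoxymethyl ether formation); the hydroxyl between the C-methyl and the butanoyl group is shielded on both sides and is pressed by the methyl group into the hydrogen bond to the carbonyl, so two equivalents of the hard, O-selective electrophile should etherify the para hydroxyl and the ortho hydroxyl next to the free ring carbon and leave that one untouched.

Step 3
Reactants: 4 1-[2-hydroxy-4,6-bis(methoxymethoxy)-3-methylphenyl]butan-1-one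
Product: 5 1-[2-methoxy-4,6-bis(methoxymethoxy)-3-methylphenyl]butan-1-one
Conditions: MeI (3 equiv), K2CO3 (3 equiv), DMF, 45 °C
Reagents that add atoms: iodomethane (MeI), CI
Why: Williamson O-methylation; carbonate in a dipolar aprotic solvent breaks the chelate of the last phenol and its phenoxide is methylated, while so weak a base leaves the ketone alpha-CH2 and both acetals untouched.

Step 4
Reactants: 5 1-[2-methoxy-4,6-bis(methoxymethoxy)-3-methylphenyl]butan-1-one
Product: 6 1-(4,6-dihydroxy-2-methoxy-3-methylphenyl)butan-1-one (outer monomer)
Conditions: conc. aq HCl (cat.), MeOH, 45 °C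
Reagents that add atoms: none
Why: Acid-catalysed acetal methanolysis (MOM cleavage); each methoxymethyl cation is captured by the solvent as volatile dimethoxymethane, so the electron-rich ring carbon between the two liberated hydroxyls sees no free formaldehyde, and the aryl methyl ether and the ketone are inert to dilute HCl.

Step 5
Reactants: 7 phloroglucinol (benzene-1,3,5-triol); 2 butanoyl chloride
Product: 8 1-(2,4,6-trihydroxyphenyl)butan-1-one (phlorobutyrophenone)
Conditions: AlCl3 (4 equiv), PhNO2-CH2Cl2, 0 °C to 40 °C; then ice, aq HCl
Reagents that add atoms: none
Why: Friedel-Crafts mono-C-acylation; all three ring carbons of 7 are equivalent and the chelated acyl group of the product slows a second acylation, so one equivalent of 2 should stop at the mono-ketone.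

Step 6
Reactants: 8 1-(2,4,6-trihydroxyphenyl)butan-1-one; 9 N,N-dimethylmethyleneiminium iodide (Eschenmoser salt, 2.2 equiv)
Product: 11 1-[3,5-bis[(dimethylamino)methyl]-2,4,6-trihydroxyphenyl]butan-1-one, via mono-aminomethyl phenol 10 (not isolated)
Conditions: dry MeCN, 0 °C to rt (bis-hydroiodide forms); then aq NaHCO3 to pH 8
Reagents that add atoms: none
Why: Mannich aminomethylation with a preformed iminium salt; each of the two unsubstituted carbons of 8 lies between two hydroxyls and adds to the salt at room temperature, where neither the mono-base 10 nor 11 loses amine, and the absence of free formaldehyde excludes methylene-bridged dimers of 8.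

Step 7
Reactants: 11 1-[3,5-bis[(dimethylamino)methyl]-2,4,6-trihydroxyphenyl]butan-1-one; 6 1-(4,6-dihydroxy-2-methoxy-3-methylphenyl)butan-1-one (2.2 equiv)
Product: 15 Agrimol C, via first ortho-quinone methide 12 (not isolated), via mono-coupled Mannich base 13 (not isolated), via second ortho-quinone methide 14 (not isolated)
Conditions: 1,4-dioxane, reflux, slow N2 sweep; then dil. aq HCl wash
Reagents that add atoms: none
Why: On heating, a phenolic OH of 11 next to a CH2NMe2 group passes its proton to the nitrogen and dimethylamine is expelled, giving ortho-quinone methide 12 with a soft electrophilic exocyclic CH2; the only unsubstituted carbon of 6 (C5, between the C4 and C6 hydroxyls and para to the methoxy group) adds to it in conjugate fashion and the dienone tautomerises back to the phenol to give 13, and the same elimination and addition on the second arm through 14 gives 15. The closest known reaction type is the thermal C-benzylation of acylphloroglucinols and other electron-rich phenols by phenolic Mannich bases through ortho-quinone methides, run here twice on one ring. No ring is closed and no stereocentre is formed. The step needs cross-coupling instead of homocoupling, C-alkylation instead of O-alkylation and a single site on the nucleophile: 11 has no unsubstituted ring carbon and cannot alkylate itself, 6 never meets formaldehyde, O-attack on the quinone methide is reversible whereas C-attack ends in rearomatisation, and 6 offers only one free carbon. Sweeping out the volatile amine drives both eliminations forward and keeps the medium close to neutral, which should limit base-mediated exchange of the methylene bridges.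

**Compound list**

1 | 2-methylphloroglucinol (2-methylbenzene-1,3,5-triol) | Cc1c(O)cc(O)cc1O | starting material
2 | butanoyl chloride | CCCC(Cl)=O | starting material
3 | 1-(2,4,6-trihydroxy-3-methylphenyl)butan-1-one | CCCC(=O)c1c(O)cc(O)c(C)c1O | intermediate
4 | 1-[2-hydroxy-4,6-bis(methoxymethoxy)-3-methylphenyl]butan-1-one | CCCC(=O)c1c(OCOC)cc(OCOC)c(C)c1O | intermediate
5 | 1-[2-methoxy-4,6-bis(methoxymethoxy)-3-methylphenyl]butan-1-one | CCCC(=O)c1c(OCOC)cc(OCOC)c(C)c1OC | intermediate
6 | 1-(4,6-dihydroxy-2-methoxy-3-methylphenyl)butan-1-one | CCCC(=O)c1c(O)cc(O)c(C)c1OC | intermediate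
7 | phloroglucinol (benzene-1,3,5-triol) | Oc1cc(O)cc(O)c1 | starting material
8 | 1-(2,4,6-trihydroxyphenyl)butan-1-one | CCCC(=O)c1c(O)cc(O)cc1O | intermediate
9 | N,N-dimethylmethyleneiminium iodide (Eschenmoser salt) | C=[N+](C)C.[I-] | starting material
10 | 1-[3-[(dimethylamino)methyl]-2,4,6-trihydroxyphenyl]butan-1-one (present in the flask as its hydroiodide) | CCCC(=O)c1c(O)cc(O)c(CN(C)C)c1O | intermediate
11 | 1-[3,5-bis[(dimethylamino)methyl]-2,4,6-trihydroxyphenyl]butan-1-one | CCCC(=O)c1c(O)c(CN(C)C)c(O)c(CN(C)C)c1O | intermediate
12 | 4-butanoyl-2-[(dimethylamino)methyl]-3,5-dihydroxy-6-methylidenecyclohexa-2,4-dien-1-one (one tautomer drawn) | CCCC(=O)C1=C(O)C(=C)C(=O)C(CN(C)C)=C1O | intermediate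
13 | 1-[3-[(3-butanoyl-2,6-dihydroxy-4-methoxy-5-methylphenyl)methyl]-5-[(dimethylamino)methyl]-2,4,6-trihydroxyphenyl]butan-1-one | CCCC(=O)c1c(O)c(Cc2c(O)c(C)c(OC)c(C(=O)CCC)c2O)c(O)c(CN(C)C)c1O | intermediate
14 | 4-butanoyl-2-[(3-butanoyl-2,6-dihydroxy-4-methoxy-5-methylphenyl)methyl]-3,5-dihydroxy-6-methylidenecyclohexa-2,4-dien-1-one (one tautomer drawn) | CCCC(=O)C1=C(O)C(=C)C(=O)C(Cc2c(O)c(C)c(OC)c(C(=O)CCC)c2O)=C1O | intermediate
15 | Agrimol C, 1-[3,5-bis[(3-butanoyl-2,6-dihydroxy-4-methoxy-5-methylphenyl)methyl]-2,4,6-trihydroxyphenyl]butan-1-one | CCCC(=O)c1c(O)c(Cc2c(O)c(C)c(OC)c(C(=O)CCC)c2O)c(O)c(Cc2c(O)c(C)c(OC)c(C(=O)CCC)c2O)c1O | target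

**Step count**

Total: 7 steps. Longest linear sequence: 5 steps (steps 1, 2, 3, 4 and 7); the central branch needs 3 (steps 5, 6 and 7).

**Steps most likely to fail**

1. Step 7, the double coupling. After the first arm has reacted, the second aminomethyl group sits in a crowded, strongly hydrogen-bonded ring and may eliminate slowly. Prolonged heating with liberated dimethylamine can then lead to re-addition of the amine, retro-Mannich loss of a bridging carbon and base-mediated exchange of aryl groups across the methylene bridges, giving symmetrical dimers and oligomers. The fallback reverses the roles of the partners and sets out from 6. Aminomethylation of its single free carbon with 9 (dry MeCN, rt, then aq NaHCO3) should give 1-[3-[(dimethylamino)methyl]-2,4-dihydroxy-6-methoxy-5-methylphenyl]butan-1-one F1. Two equivalents of F1 heated with 8 in dioxane under a nitrogen sweep should then alkylate both free carbons of the central ring. Each electrophile has to eliminate only once and the nucleophile is the less hindered partner; F1 has no free ring carbon and cannot alkylate itself. This fallback comes back to the route at 15.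

2. Step 2, the partial etherification. The second equivalent of MOMCl may discriminate poorly between the two chelated ortho hydroxyls, or protection may run on to the tris-ether. In the desired bis-ether the lone aromatic hydrogen should show NOE contacts to both OCH2O groups and the C-methyl to only one; an isomer that fails this test is removed by chromatography. If the selectivity proves unusable, the fallback sets out from 8, in which the two ortho hydroxyls are equivalent. MOMCl and iPr2NEt should give 1-[2-hydroxy-4,6-bis(methoxymethoxy)phenyl]butan-1-one F2 as the only chelated bis-ether. Iodination ortho to the remaining phenol (N-iodosuccinimide, DMF, 0 °C) should give 1-[2-hydroxy-3-iodo-4,6-bis(methoxymethoxy)phenyl]butan-1-one F3. Suzuki-Miyaura methylation (trimethylboroxine, PdCl2(dppf), K2CO3, dioxane-water, 90 °C) then places the C-methyl next to the free hydroxyl. This fallback comes back to the route at 4.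

3. Step 6, the double aminomethylation. The second aminomethylation may stay incomplete, or the mono-base 10, which still carries a nucleophilic ring carbon, may lose amine prematurely and condense with itself; the zwitterionic bis-base may also resist isolation. The fallback sets out from 8 and introduces both carbons at the aldehyde oxidation level. Double Rieche formylation (Cl2CHOMe, TiCl4, CH2Cl2, 0 °C) should give the stable, crystalline 5-butanoyl-2,4,6-trihydroxybenzene-1,3-dicarbaldehyde F4. Double reductive amination with dimethylamine and NaBH(OAc)3 in 1,2-dichloroethane then gives the bis-amine without any intermediate that is both nucleophile and latent quinone methide. This fallback comes back to the route at 11.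

**Further compounds**

F1 | step 7 | 1-[3-[(dimethylamino)methyl]-2,4-dihydroxy-6-methoxy-5-methylphenyl]butan-1-one | CCCC(=O)c1c(O)c(CN(C)C)c(O)c(C)c1OC
F2 | step 2 | 1-[2-hydroxy-4,6-bis(methoxymethoxy)phenyl]butan-1-one | CCCC(=O)c1c(O)cc(OCOC)cc1OCOC
F3 | step 2 | 1-[2-hydroxy-3-iodo-4,6-bis(methoxymethoxy)phenyl]butan-1-one | CCCC(=O)c1c(O)c(I)c(OCOC)cc1OCOC
F4 | step 6 | 5-butanoyl-2,4,6-trihydroxybenzene-1,3-dicarbaldehyde | CCCC(=O)c1c(O)c(C=O)c(O)c(C=O)c1O
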